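All runs are simulated with made-up constants; the scatter is artificial.

Carrying the midnight run's 0.1949 M of Q over to the autumn flask as a concentration is the trap: against a charge of 0.620 M it makes a share of 31.4%, and that share assumes a rate that takes no notice of L.

| flask | L | E | time |
|---|---|---|---|
| midnight | 0.250 M | 0.0250 M |  |
| spring | 0.250 M | 0.0380 M |  |
| autumn | 0.620 M | 0.0250 M | 36 min |

| run | time / min | [Q] / M |
|---|---|---|
| midnight run | 1.6 | 0.0146 |
| midnight run | 4.9 | 0.0476 |
| midnight run | 9.3 | 0.0820 |
| midnight run | 15 | 0.1185 |
| midnight run | 21 | 0.1476 |
| midnight run | 28 | 0.1740 |
| midnight run | 36 | 0.1949 |
| spring run | 1.6 | 0.0250 |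
| spring run | 4.9 | 0.0693 |
| spring run | 9.3 | 0.1135 |
| spring run | 15 | 0.1562 |
| spring run | 21 | 0.1841 |
| spring run | 28 | 0.2102 |
| spring run | 36 | 0.2267 |

(standard deviation of a reading: 0.001 M)

1. the power of [E] that the first rate follows, about the charge of the midnight run; measure it at two percent of L made into Q
2. Q in the autumn run at 36 min, as a share of the L charged

- Overall: L -> Q, with E as catalyst.
- Constant volume, constant temperature.
- An order is taken over about fifteen percent of the charge, up and down.

At 36 min the midnight run reads 0.0420 /min on the fraction clock, the natural logarithm of L charged over L left, divided by the time, which is a pseudo-first-order constant if it holds still. One reading cannot show that, and at 9.3 min the same clock stands higher than that, at 0.0427 /min. But the gap is 7.33 × 10⁻⁴ /min, while one standard deviation of the last reading is worth 5.04 × 10⁻⁴ /min on the clock, so the drift is not far outside the scatter.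

A steady clock means that the fraction made at a given time and E takes no notice of the charge, so the autumn run, with the midnight E, should reach 78.0% at 36 min. The objection is that the autumn charge is 2.48 times the 0.250 M of both runs so far, so this estimate is an extrapolation.

The spring clock at 36 min reads 0.0659 /min, which against the ratio of E gives an order of 1.08. Here the doubt is that two percent turned lies before the first midnight reading, which already holds 5.84% of the charge, so this order is carried back from later times.

The forecast differs slightly from this reckoning, with 1.03 for the order and 78.2% for the share, and its ground is: “With first order in L, the fractional conversion does not depend on the charge.”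

The simulation gives an order of 1.1 and a share of 78.2%, and the forecast is right on both.

    E + L → Q + E (1.788 /M/min)
    E + Qa → Xi
    L → Q (0.004290 /min)

In the midnight run, Qa took 15.0% of the E charged into Xi at once, leaving 85.0% of it free. From then to 36 min in the midnight run, that E turned L into Q while L also turned by itself, the two together running at a first-order constant of 0.0423 /min. The clock puts half of the charge at 16.5 min in the midnight run against 16.4 min, and at 10.5 min in the spring run against 10.6 min, and its 78.0% for the autumn run stands beside 78.2%.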